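The readings come from a simulation for an exercise; noise was put on by code.

Take time out first: divide the gain of monomer in chains by the loss of free monomer. In the midnight run, from 6.00 h to 12.0 h, this share reads 0.503. Assume free monomer keeps falling by the same factor per hour. Then at 25 h it reads 12.7 %, and monomer in chains reads 37.2 %. At 12.0 h the three runs show 26.4 %, 27.2 % and 27.4 % in chains. But they span just 0.058 M to 0.077 M of free monomer, and delta and theta lie outside that span. So take that fraction for both new flasks as a rough assumption, not as a reading.

all flasks: initiator 0.24 mM

| flask | free monomer | transfer agent | protic impurity | remark | time |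
|---|---|---|---|---|---|
| midnight | 0.058 M | 5 mM | 0.010 M | run made earlier |  |
| autumn | 0.066 M | 5 mM | 0.010 M | run made earlier |  |
| dawn | 0.077 M | 5 mM | 0.010 M | run made earlier |  |
| delta | 0.050 M | 5.00 mM | 0.0100 M |  | 25 h |
| theta | 0.10 M | 5.00 mM | 0.0100 M |  | 25 h |

| run | time / h | monomer in chains / % | free monomer / % |
|---|---|---|---|
| midnight | 1.00 | 2.9 | 87.2 |
| midnight | 3.00 | 9.3 | 69.4 |
| midnight | 6.00 | 16.5 | 53.8 |
| midnight | 8.00 | 20.0 | 45.9 |
| midnight | 12.0 | 26.4 | 34.1 |
| autumn | 1.00 | 3.6 | 87.1 |
| autumn | 2.00 | 6.5 | 77.6 |
| autumn | 4.00 | 12.2 | 64.6 |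
| autumn | 6.00 | 16.5 | 54.7 |
| autumn | 12.0 | 27.2 | 35.5 |
| dawn | 1.00 | 3.4 | 87.7 |
| dawn | 3.00 | 9.7 | 70.8 |
| dawn | 6.00 | 17.3 | 56.4 |
| dawn | 8.00 | 21.3 | 48.2 |
| dawn | 12.0 | 27.4 | 36.7 |

(readings scatter by 0.3 percentage points)

- which of the two ends with the longer chains by the average number of monomer units in a chain (chains begun, living or dead) ("neither" if they lie within 10 %) (delta / theta / neither)
- average number of monomer units in a chain (chains begun, living or dead) at the end, delta
- average number of monomer units in a chain (chains begun, living or dead) at the end, theta

- the average divides the monomer in chains by the number of chains begun, living and dead together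
- the earlier runs do not show the number of chains; that part of a forecast is a guess

Now apply my bench rule: one initiator, one chain. Length (the number-average degree of polymerisation) is then the fraction in chains times the charge ratio [free monomer]/[initiator], 417 in theta and 208 in delta. My reckoning gives 77.4 for delta and 155 for theta.

The rule stops where chains begin without initiator. Transfer agent is charged at 20.8 times the initiator, so 4.80 % of it, turned into new chains, equals the initiator charge. No reading shows this.

The forecast says theta, with 10 (2.5 to 60) for delta and 20 (5 to 120) for theta. On chains begun it differs from my rule: “I guess about 2 mM.”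

The flask gives theta, with 77.2 in delta and 171 in theta.

    free monomer + initiator → living end + monomer in chains (k = 54.0 M⁻¹ h⁻¹)
    free monomer + living end → monomer in chains + living end, rate k2*[living end]*[free monomer] (k = 180 M⁻¹ h⁻¹)
    living end + transfer agent → dead chain (kL = 2.00 M⁻¹ h⁻¹)
    free monomer → uncatalysed product (k = 0.0330 h⁻¹)
    protic impurity + free monomer → quenched substrate (k = 9.90 M⁻¹ h⁻¹)
    initiator → spent initiator (k = 0.130 h⁻¹)

In theta, quenching ran early, half its turnover done by 0.739 h, against 7.06 h for growth, and initiator stood at 0 % of its charge at 12.5 h. At 25.0 h, living end 1.83 × 10⁻⁴ M and dead chain 5.12 × 10⁻⁵ M make 0.234 mM chains begun, with 99.0 % of the transfer agent left. Forecast and flask part here: chains begun lie near the initiator charge 0.24 mM. Monomer in chains, 40.0 %, times 417 gives 167, beside 171.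

Take a neighbour of theta charged with 0.40 M of free monomer. Its charge ratio is 1670, and with 44.0 % in chains that gives 733; the computed length is 738.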